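## Retrosynthetic overview

1. The two esters and the silyl ether go on/off last; the C5 oxygen and the C4 methylidene come from the β-epoxide of a C4(methyl)=C5 alkene, opened by trivalent titanium.
2. The C3 oxygen (α) and the trans ring fusion (H-3a β) come from a 3α,3aα-epoxy ketone by palladium-catalysed formate hydrogenolysis with inversion; the epoxide face is set by a 2α-hydroxyl-directed epoxidation.
3. Key step: an intramolecular Pauson–Khand reaction of the acyclic dienyne 14. No ring exists before it; the six- and five-membered rings form together in step 9 (instead of annulating a cyclopentanone onto a chiral-pool cyclohexanone and adding the side chain by aldol).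
4. Dienyne 14 comes from an Evans alkylation of an isovaleryl imide with a (Z)-enynyl bromide (sets C7), then Wittig olefination and CBS reduction (sets C1′).

Assumption: (2R)-2-methylbutanoic acid 20 and (2E)-3-methylpent-2-enoic acid 24 are bought as the single isomers shown.

Convention: bicyclic compounds carry indane numbering (C1 side-chain carbon, C2 carbonyl carbon, C3 acyloxy carbon, C3a/C7a ring fusion, C4 methyl/methylidene carbon, C5 carbinol carbon, C7 isopropyl carbon). β is the face of H-3a and of the C5 oxygen in the target; H-7a, the C1 side chain, the C3 oxygen and the isopropyl group are α.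

## Route

Step 1
Reactants: 1 (4S)-4-benzyl-1,3-oxazolidin-2-one; 2 3-methylbutanoyl chloride
Product: 4 (4S)-4-benzyl-3-(3-methylbutanoyl)-1,3-oxazolidin-2-one, via lithium oxazolidinonide 3 (not isolated)
Conditions: n-BuLi, THF, −78 °C; then 2, −78 → 0 °C
Reagents that add atoms: none
Why: N-acylation of the lithiated Evans auxiliary by an acid chloride is fast and clean, and no stereocentre is formed.

Step 2
Reactants: 5 (2Z)-3-methylpent-2-en-4-yn-1-ol
Product: 6 (3Z)-5-bromo-3-methylpent-3-en-1-yne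
Conditions: CBr4, PPh3, CH2Cl2, 0 °C
Reagents that add atoms: carbon tetrabromide, BrC(Br)(Br)Br
Why: The Appel reaction converts the primary allylic alcohol into the bromide under neutral conditions that leave the Z-enyne geometry untouched.

Step 3
Reactants: 4 (4S)-4-benzyl-3-(3-methylbutanoyl)-1,3-oxazolidin-2-one; 6 (3Z)-5-bromo-3-methylpent-3-en-1-yne
Product: 8 (4S)-4-benzyl-3-[(2S,4Z)-5-methyl-2-(propan-2-yl)hept-4-en-6-ynoyl]-1,3-oxazolidin-2-one, via sodium Z-enolate 7 (not isolated)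
Conditions: NaN(SiMe3)2, THF, −78 °C; then 6, −78 → −40 °C
Reagents that add atoms: none
Why: Evans asymmetric alkylation: the chelated Z-enolate is alkylated by the reactive allylic bromide on the face opposite the benzyl group, which sets the future C7 as S.

Step 4
Reactants: 8 (4S)-4-benzyl-3-[(2S,4Z)-5-methyl-2-(propan-2-yl)hept-4-en-6-ynoyl]-1,3-oxazolidin-2-one
Product: 9 (2S,4Z)-5-methyl-2-(propan-2-yl)hept-4-en-6-yn-1-ol
Conditions: LiBH4, MeOH (1 equiv), Et2O, 0 °C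
Reagents that add atoms: none
Why: Reductive cleavage of the imide by borohydride removes the auxiliary without touching the α-stereocentre, the alkene or the alkyne.

Step 5
Reactants: 9 (2S,4Z)-5-methyl-2-(propan-2-yl)hept-4-en-6-yn-1-ol
Product: 10 (2S,4Z)-5-methyl-2-(propan-2-yl)hept-4-en-6-ynal
Conditions: Dess–Martin periodinane, CH2Cl2, 0 °C → rt
Reagents that add atoms: none
Why: Dess–Martin oxidation gives the α-branched aldehyde under mild conditions without epimerisation; it is used at once.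

Step 6
Reactants: 10 (2S,4Z)-5-methyl-2-(propan-2-yl)hept-4-en-6-ynal; 11 1-(triphenylphosphoranylidene)propan-2-one
Product: 12 (3E,5S,7Z)-8-methyl-5-(propan-2-yl)deca-3,7-dien-9-yn-2-one
Conditions: toluene, 80 °C
Reagents that add atoms: none
Why: Wittig olefination with a stabilised ylide gives the E-enone, and the base-free conditions preserve the α-stereocentre and the free terminal alkyne.

Step 7
Reactants: 12 (3E,5S,7Z)-8-methyl-5-(propan-2-yl)deca-3,7-dien-9-yn-2-one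
Product: 13 (2R,3E,5S,7Z)-8-methyl-5-(propan-2-yl)deca-3,7-dien-9-yn-2-ol
Conditions: (3aS)-1-methyl-3,3-diphenyltetrahydro-1H,3H-pyrrolo[1,2-c][1,3,2]oxazaborole (20 mol %), catecholborane, toluene, −78 °C
Reagents that add atoms: none
Why: Corey–Bakshi–Shibata reduction is 1,2-selective on enones and catalyst-controlled (alkenyl as the large group), so the S-catalyst gives the R-carbinol (future C1′); catecholborane at −78 °C does not hydroborate the alkenes or the alkyne.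

Step 8
Reactants: 13 (2R,3E,5S,7Z)-8-methyl-5-(propan-2-yl)deca-3,7-dien-9-yn-2-ol
Product: 14 tert-butyl(dimethyl){[(2R,3E,5S,7Z)-8-methyl-5-(propan-2-yl)deca-3,7-dien-9-yn-2-yl]oxy}silane
Conditions: TBSCl, imidazole, DMF, rt
Reagents that add atoms: tert-butyldimethylsilyl chloride, CC(C)(C)[Si](C)(C)Cl
Why: Standard silylation protects the secondary alcohol for the rest of the route; no stereocentre is affected.

Step 9
Reactants: 14 tert-butyl(dimethyl){[(2R,3E,5S,7Z)-8-methyl-5-(propan-2-yl)deca-3,7-dien-9-yn-2-yl]oxy}silane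
Product: 15 (1S,7S,7aR)-1-[(1R)-1-{[tert-butyl(dimethyl)silyl]oxy}ethyl]-4-methyl-7-(propan-2-yl)-1,6,7,7a-tetrahydro-2H-inden-2-one
Conditions: Co2(CO)8 (0.3 equiv), tetramethylthiourea (1.8 equiv), CO (1 atm), toluene, 80 °C
Reagents that add atoms: carbon monoxide, [C-]#[O+]
Why: Intramolecular Pauson–Khand reaction: the rigid Z-enyne holds alkyne and alkene close (as an aryl tether does) so both rings close at once; the E-alkene geometry is transferred (C1 side chain trans to C7 across the new ring), and C7a forms with H-7a anti to H-7 because the isopropyl group sits pseudo-equatorial in the chair-like insertion transition state.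

Step 10
Reactants: 15 (1S,7S,7aR)-1-[(1R)-1-{[tert-butyl(dimethyl)silyl]oxy}ethyl]-4-methyl-7-(propan-2-yl)-1,6,7,7a-tetrahydro-2H-inden-2-one
Product: 16 1α-[(1R)-1-{[tert-butyl(dimethyl)silyl]oxy}ethyl]-4-methyl-7α-(propan-2-yl)-2,6,7,7a-tetrahydro-1H-inden-2α-ol (H-7a α)
Conditions: LiBH(s-Bu)3, THF, −78 °C; then H2O
Reagents that add atoms: none
Why: The bulky hydride reduces the carbonyl 1,2 (the β-carbon is fully substituted, which blocks conjugate reduction) from the β face, anti to the adjacent α side chain, giving the 2α-alcohol.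

Step 11
Reactants: 16 1α-[(1R)-1-{[tert-butyl(dimethyl)silyl]oxy}ethyl]-4-methyl-7α-(propan-2-yl)-2,6,7,7a-tetrahydro-1H-inden-2α-ol
Product: 17 1α-[(1R)-1-{[tert-butyl(dimethyl)silyl]oxy}ethyl]-3α,3aα-epoxy-4-methyl-7α-(propan-2-yl)-2,3,3a,6,7,7a-hexahydro-1H-inden-2α-ol (H-7a α)
Conditions: VO(acac)2 (5 mol %), t-BuOOH, CH2Cl2, 0 °C
Reagents that add atoms: tert-butyl hydroperoxide, CC(C)(C)OO
Why: Sharpless–Michaelson hydroxyl-directed epoxidation delivers oxygen to the allylic C3=C3a alkene on the face of the 2α-OH, and the remote C4=C5 alkene is out of reach of the vanadium alkoxide.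

Step 12
Reactants: 17 1α-[(1R)-1-{[tert-butyl(dimethyl)silyl]oxy}ethyl]-3α,3aα-epoxy-4-methyl-7α-(propan-2-yl)-2,3,3a,6,7,7a-hexahydro-1H-inden-2α-ol
Product: 18 1α-[(1R)-1-{[tert-butyl(dimethyl)silyl]oxy}ethyl]-3α,3aα-epoxy-4-methyl-7α-(propan-2-yl)-1,3,3a,6,7,7a-hexahydro-2H-inden-2-one (H-7a α)
Conditions: Dess–Martin periodinane, pyridine, CH2Cl2, 0 °C
Reagents that add atoms: none
Why: Dess–Martin oxidation buffered by pyridine returns the C2 ketone without opening the acid-labile vinyl epoxide.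

Step 13
Reactants: 18 1α-[(1R)-1-{[tert-butyl(dimethyl)silyl]oxy}ethyl]-3α,3aα-epoxy-4-methyl-7α-(propan-2-yl)-1,3,3a,6,7,7a-hexahydro-2H-inden-2-one
Product: 19 (1S,3S,3aR,7S,7aS)-1-[(1R)-1-{[tert-butyl(dimethyl)silyl]oxy}ethyl]-3-hydroxy-4-methyl-7-(propan-2-yl)-1,3,3a,6,7,7a-hexahydro-2H-inden-2-one
Conditions: Pd2(dba)3·CHCl3 (5 mol %), n-Bu3P (20 mol %), HCO2H, Et3N, 1,4-dioxane, rt
Reagents that add atoms: none
Why: Tsuji–Shimizu hydrogenolysis of an alkenyl oxirane: zerovalent palladium ionises the tertiary allylic C3a–O bond anti to the epoxide, and hydride from formate passes from the metal (β face) to the more substituted allyl terminus C3a, so C3a is inverted (H-3a β, trans fusion) while C3 keeps its α-oxygen and C4=C5 stays in place.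

Step 14
Reactants: 19 (1S,3S,3aR,7S,7aS)-1-[(1R)-1-{[tert-butyl(dimethyl)silyl]oxy}ethyl]-3-hydroxy-4-methyl-7-(propan-2-yl)-1,3,3a,6,7,7a-hexahydro-2H-inden-2-one; 20 (2R)-2-methylbutanoic acid
Product: 21 (1S,3S,3aR,7S,7aS)-1-[(1R)-1-{[tert-butyl(dimethyl)silyl]oxy}ethyl]-4-methyl-3-{[(2R)-2-methylbutanoyl]oxy}-7-(propan-2-yl)-1,3,3a,6,7,7a-hexahydro-2H-inden-2-one
Conditions: DCC, 4-(dimethylamino)pyridine (10 mol %), CH2Cl2, 0 °C → rt
Reagents that add atoms: none
Why: Steglich esterification acylates the α-ketol hydroxyl under mild conditions that epimerise neither C3 nor the α-centre of the acid.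

Step 15
Reactants: 21 (1S,3S,3aR,7S,7aS)-1-[(1R)-1-{[tert-butyl(dimethyl)silyl]oxy}ethyl]-4-methyl-3-{[(2R)-2-methylbutanoyl]oxy}-7-(propan-2-yl)-1,3,3a,6,7,7a-hexahydro-2H-inden-2-one
Product: 22 1α-[(1R)-1-{[tert-butyl(dimethyl)silyl]oxy}ethyl]-4β,5β-epoxy-4-methyl-3α-{[(2R)-2-methylbutanoyl]oxy}-7α-(propan-2-yl)octahydro-2H-inden-2-one (H-3a β, H-7a α)
Conditions: dimethyldioxirane, acetone/CH2Cl2, −20 → 0 °C
Reagents that add atoms: dimethyldioxirane, CC1(C)OO1
Why: Neutral Murray epoxidation of the only remaining alkene; the α-oriented pseudo-axial acyloxy group at C3 hangs under C4, so the reagent should approach from the β face.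

Step 16
Reactants: 22 1α-[(1R)-1-{[tert-butyl(dimethyl)silyl]oxy}ethyl]-4β,5β-epoxy-4-methyl-3α-{[(2R)-2-methylbutanoyl]oxy}-7α-(propan-2-yl)octahydro-2H-inden-2-one
Product: 23 (1S,3S,3aR,5R,7S,7aS)-1-[(1R)-1-{[tert-butyl(dimethyl)silyl]oxy}ethyl]-5-hydroxy-4-methylidene-3-{[(2R)-2-methylbutanoyl]oxy}-7-(propan-2-yl)octahydro-2H-inden-2-one
Conditions: Cp2TiCl2 (2.5 equiv), Mn dust, THF, rt; then 0.5 M aq. HCl
Reagents that add atoms: none
Why: Nugent–RajanBabu opening by trivalent titanium (Cp2TiCl): homolysis of the more substituted C4–O bond gives the tertiary C4 radical, which is trapped by a second titanium and loses a methyl hydrogen by β-hydride elimination to give the exocyclic alkene; the C5–O bond is never broken, so the 5β-OH comes from the epoxide face.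

Step 17
Reactants: 23 (1S,3S,3aR,5R,7S,7aS)-1-[(1R)-1-{[tert-butyl(dimethyl)silyl]oxy}ethyl]-5-hydroxy-4-methylidene-3-{[(2R)-2-methylbutanoyl]oxy}-7-(propan-2-yl)octahydro-2H-inden-2-one; 24 (2E)-3-methylpent-2-enoic acid
Product: 25 (1S,3S,3aR,5R,7S,7aS)-1-[(1R)-1-{[tert-butyl(dimethyl)silyl]oxy}ethyl]-4-methylidene-3-{[(2R)-2-methylbutanoyl]oxy}-2-oxo-7-(propan-2-yl)octahydro-1H-inden-5-yl (2E)-3-methylpent-2-enoate
Conditions: DCC, 4-(dimethylamino)pyridine, CH2Cl2, rt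
Reagents that add atoms: none
Why: Steglich esterification of the axial allylic alcohol proceeds with retention at C5, and the E-acid is the more stable geometry so it does not drift.

Step 18
Reactants: 25 (1S,3S,3aR,5R,7S,7aS)-1-[(1R)-1-{[tert-butyl(dimethyl)silyl]oxy}ethyl]-4-methylidene-3-{[(2R)-2-methylbutanoyl]oxy}-2-oxo-7-(propan-2-yl)octahydro-1H-inden-5-yl (2E)-3-methylpent-2-enoate
Product: 26 (1S,3S,3aR,5R,7S,7aS)-1-[(1R)-1-hydroxyethyl]-4-methylidene-3-{[(2R)-2-methylbutanoyl]oxy}-2-oxo-7-(propan-2-yl)octahydro-1H-inden-5-yl (2E)-3-methylpent-2-enoate (CNP0224363.2)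
Conditions: HF·pyridine, pyridine, THF, 0 °C → rt
Reagents that add atoms: none
Why: Fluoride-assisted desilylation under weakly acidic conditions frees the β-hydroxy ketone without retro-aldol, elimination or ester cleavage.

## Compound list

1 | (4S)-4-benzyl-1,3-oxazolidin-2-one | O=C1N[C@@H](Cc2ccccc2)CO1 | starting material
2 | 3-methylbutanoyl chloride | CC(C)CC(Cl)=O | starting material
3 | lithium (4S)-4-benzyl-2-oxo-1,3-oxazolidin-3-ide | [Li+].O=C1[N-][C@@H](Cc2ccccc2)CO1 | intermediate (not isolated)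
4 | (4S)-4-benzyl-3-(3-methylbutanoyl)-1,3-oxazolidin-2-one | CC(C)CC(=O)N1[C@@H](Cc2ccccc2)COC1=O | intermediate
5 | (2Z)-3-methylpent-2-en-4-yn-1-ol | OC/C=C(/C)C#C | starting material
6 | (3Z)-5-bromo-3-methylpent-3-en-1-yne | BrC/C=C(/C)C#C | intermediate
7 | sodium (1Z)-1-[(4S)-4-benzyl-2-oxo-1,3-oxazolidin-3-yl]-3-methylbut-1-en-1-olate | [Na+].CC(C)/C=C(\[O-])N1[C@@H](Cc2ccccc2)COC1=O | intermediate (not isolated)
8 | (4S)-4-benzyl-3-[(2S,4Z)-5-methyl-2-(propan-2-yl)hept-4-en-6-ynoyl]-1,3-oxazolidin-2-one | O=C([C@H](C(C)C)C/C=C(/C)C#C)N1[C@@H](Cc2ccccc2)COC1=O | intermediate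
9 | (2S,4Z)-5-methyl-2-(propan-2-yl)hept-4-en-6-yn-1-ol | OC[C@H](C(C)C)C/C=C(/C)C#C | intermediate
10 | (2S,4Z)-5-methyl-2-(propan-2-yl)hept-4-en-6-ynal | O=C[C@H](C(C)C)C/C=C(/C)C#C | intermediate
11 | 1-(triphenylphosphoranylidene)propan-2-one | CC(=O)C=P(c1ccccc1)(c1ccccc1)c1ccccc1 | starting material
12 | (3E,5S,7Z)-8-methyl-5-(propan-2-yl)deca-3,7-dien-9-yn-2-one | CC(=O)/C=C/[C@H](C(C)C)C/C=C(/C)C#C | intermediate
13 | (2R,3E,5S,7Z)-8-methyl-5-(propan-2-yl)deca-3,7-dien-9-yn-2-ol | C[C@@H](O)/C=C/[C@H](C(C)C)C/C=C(/C)C#C | intermediate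
14 | tert-butyl(dimethyl){[(2R,3E,5S,7Z)-8-methyl-5-(propan-2-yl)deca-3,7-dien-9-yn-2-yl]oxy}silane | C[C@@H](O[Si](C)(C)C(C)(C)C)/C=C/[C@H](C(C)C)C/C=C(/C)C#C | intermediate
15 | (1S,7S,7aR)-1-[(1R)-1-{[tert-butyl(dimethyl)silyl]oxy}ethyl]-4-methyl-7-(propan-2-yl)-1,6,7,7a-tetrahydro-2H-inden-2-one | O=C1C=C2C(C)=CC[C@@H](C(C)C)[C@@H]2[C@H]1[C@@H](C)O[Si](C)(C)C(C)(C)C | intermediate
16 | 1α-[(1R)-1-{[tert-butyl(dimethyl)silyl]oxy}ethyl]-4-methyl-7α-(propan-2-yl)-2,6,7,7a-tetrahydro-1H-inden-2α-ol (H-7a α) | O[C@H]1C=C2C(C)=CC[C@@H](C(C)C)[C@@H]2[C@H]1[C@@H](C)O[Si](C)(C)C(C)(C)C | intermediate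
17 | 1α-[(1R)-1-{[tert-butyl(dimethyl)silyl]oxy}ethyl]-3α,3aα-epoxy-4-methyl-7α-(propan-2-yl)-2,3,3a,6,7,7a-hexahydro-1H-inden-2α-ol (H-7a α) | O[C@H]1[C@H]2O[C@]23C(C)=CC[C@@H](C(C)C)[C@@H]3[C@H]1[C@@H](C)O[Si](C)(C)C(C)(C)C | intermediate
18 | 1α-[(1R)-1-{[tert-butyl(dimethyl)silyl]oxy}ethyl]-3α,3aα-epoxy-4-methyl-7α-(propan-2-yl)-1,3,3a,6,7,7a-hexahydro-2H-inden-2-one (H-7a α) | O=C1[C@H]2O[C@]23C(C)=CC[C@@H](C(C)C)[C@@H]3[C@H]1[C@@H](C)O[Si](C)(C)C(C)(C)C | intermediate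
19 | (1S,3S,3aR,7S,7aS)-1-[(1R)-1-{[tert-butyl(dimethyl)silyl]oxy}ethyl]-3-hydroxy-4-methyl-7-(propan-2-yl)-1,3,3a,6,7,7a-hexahydro-2H-inden-2-one | O=C1[C@@H](O)[C@H]2C(C)=CC[C@@H](C(C)C)[C@@H]2[C@H]1[C@@H](C)O[Si](C)(C)C(C)(C)C | intermediate
20 | (2R)-2-methylbutanoic acid | CC[C@@H](C)C(=O)O | starting material
21 | (1S,3S,3aR,7S,7aS)-1-[(1R)-1-{[tert-butyl(dimethyl)silyl]oxy}ethyl]-4-methyl-3-{[(2R)-2-methylbutanoyl]oxy}-7-(propan-2-yl)-1,3,3a,6,7,7a-hexahydro-2H-inden-2-one | O=C1[C@@H](OC(=O)[C@H](C)CC)[C@H]2C(C)=CC[C@@H](C(C)C)[C@@H]2[C@H]1[C@@H](C)O[Si](C)(C)C(C)(C)C | intermediate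
22 | 1α-[(1R)-1-{[tert-butyl(dimethyl)silyl]oxy}ethyl]-4β,5β-epoxy-4-methyl-3α-{[(2R)-2-methylbutanoyl]oxy}-7α-(propan-2-yl)octahydro-2H-inden-2-one (H-3a β, H-7a α) | O=C1[C@@H](OC(=O)[C@H](C)CC)[C@H]2[C@]3(C)O[C@@H]3C[C@@H](C(C)C)[C@@H]2[C@H]1[C@@H](C)O[Si](C)(C)C(C)(C)C | intermediate
23 | (1S,3S,3aR,5R,7S,7aS)-1-[(1R)-1-{[tert-butyl(dimethyl)silyl]oxy}ethyl]-5-hydroxy-4-methylidene-3-{[(2R)-2-methylbutanoyl]oxy}-7-(propan-2-yl)octahydro-2H-inden-2-one | C=C1[C@H]2[C@@H]([C@@H]([C@@H](C)O[Si](C)(C)C(C)(C)C)C(=O)[C@H]2OC(=O)[C@H](C)CC)[C@H](C(C)C)C[C@H]1O | intermediate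
24 | (2E)-3-methylpent-2-enoic acid | CC/C(C)=C/C(=O)O | starting material
25 | (1S,3S,3aR,5R,7S,7aS)-1-[(1R)-1-{[tert-butyl(dimethyl)silyl]oxy}ethyl]-4-methylidene-3-{[(2R)-2-methylbutanoyl]oxy}-2-oxo-7-(propan-2-yl)octahydro-1H-inden-5-yl (2E)-3-methylpent-2-enoate | C=C1[C@H]2[C@@H]([C@@H]([C@@H](C)O[Si](C)(C)C(C)(C)C)C(=O)[C@H]2OC(=O)[C@H](C)CC)[C@H](C(C)C)C[C@H]1OC(=O)/C=C(\C)CC | intermediate
26 | (1S,3S,3aR,5R,7S,7aS)-1-[(1R)-1-hydroxyethyl]-4-methylidene-3-{[(2R)-2-methylbutanoyl]oxy}-2-oxo-7-(propan-2-yl)octahydro-1H-inden-5-yl (2E)-3-methylpent-2-enoate | C=C1[C@H]2[C@@H]([C@@H]([C@@H](C)O)C(=O)[C@H]2OC(=O)[C@H](C)CC)[C@H](C(C)C)C[C@H]1OC(=O)/C=C(\C)CC | target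

## Totals and risks

Total step count: 18. Longest linear sequence: 17 steps (steps 1 and 3–18, from 1 to 26; step 2 is a one-step side branch).

The three steps most likely to fail:

**Step 9 (Pauson–Khand).** The alkene is E-1,2-disubstituted and flanked by two branched carbons, so insertion may be slow, and the selectivity at C7a rests only on the allylic isopropyl centre. Fallback, setting out from 10: methylenation with Ph3P=CH2 (THF, 0 °C) gives (3Z,6S)-3-methyl-6-(propan-2-yl)octa-3,7-dien-1-yne F1, whose unhindered terminal alkene cyclises under the same cobalt/CO conditions to (7S,7aS)-4-methyl-7-(propan-2-yl)-1,6,7,7a-tetrahydro-2H-inden-2-one F2. Kinetic α′-deprotonation with LiN(i-Pr)2, transmetalation with Cp2ZrCl2 and addition of acetaldehyde then gives (1S,7S,7aR)-1-[(1R)-1-hydroxyethyl]-4-methyl-7-(propan-2-yl)-1,6,7,7a-tetrahydro-2H-inden-2-one F3. Zirconium enolates give syn aldols whatever the enolate geometry, and the aldehyde approaches C1 on the α face, away from the six-membered ring. Silylation with TBSOTf and 2,6-lutidine comes back to the route at 15.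

**Step 13 (palladium/formate hydrogenolysis of the epoxy ketone).** Zerovalent palladium could instead cleave the C3–O bond next to the carbonyl and give the β-hydroxy ketone. Fallback, setting out from 17: silylation with chlorotriethylsilane and imidazole gives the 2α-triethylsilyl ether of 17 F4, in which only the allylic ionisation is possible. The same palladium/formate conditions give the 3α-hydroxy-2α-triethylsilyloxy trans-fused hexahydroindene F5. Steglich esterification with 20 gives its 3α-(2R)-2-methylbutanoate F6. Pyridinium p-toluenesulfonate in methanol removes only the triethylsilyl group to give the 2α-alcohol F7. Dess–Martin oxidation comes back to the route at 21.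

**Step 15 (face of the C4=C5 epoxidation).** The β preference rests on shielding by the C3 acyloxy group alone. Fallback, setting out from 21: if dimethyldioxirane delivers mainly the 4α,5α-epoxide of 21 F8, it is carried through the same titanium opening to the 5α-hydroxy epimer of 23 F9. A Mitsunobu esterification with 24 (PPh3, diisopropyl azodicarboxylate, toluene, 0 °C) then inverts C5 while installing the enoate and comes back to the route at 25.

## Further compounds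

F1 | step 9 | (3Z,6S)-3-methyl-6-(propan-2-yl)octa-3,7-dien-1-yne | C=C[C@H](C(C)C)C/C=C(/C)C#C
F2 | step 9 | (7S,7aS)-4-methyl-7-(propan-2-yl)-1,6,7,7a-tetrahydro-2H-inden-2-one | O=C1C=C2C(C)=CC[C@@H](C(C)C)[C@@H]2C1
F3 | step 9 | (1S,7S,7aR)-1-[(1R)-1-hydroxyethyl]-4-methyl-7-(propan-2-yl)-1,6,7,7a-tetrahydro-2H-inden-2-one | O=C1C=C2C(C)=CC[C@@H](C(C)C)[C@@H]2[C@H]1[C@@H](C)O
F4 | step 13 | 2α-triethylsilyl ether of 17 (3α,3aα-epoxide, H-7a α) | CC[Si](CC)(CC)O[C@H]1[C@H]2O[C@]23C(C)=CC[C@@H](C(C)C)[C@@H]3[C@H]1[C@@H](C)O[Si](C)(C)C(C)(C)C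
F5 | step 13 | 1α-[(1R)-1-{[tert-butyl(dimethyl)silyl]oxy}ethyl]-4-methyl-7α-(propan-2-yl)-2α-(triethylsilyloxy)-2,3,3a,6,7,7a-hexahydro-1H-inden-3α-ol (H-3a β, H-7a α) | CC[Si](CC)(CC)O[C@H]1[C@@H](O)[C@H]2C(C)=CC[C@@H](C(C)C)[C@@H]2[C@H]1[C@@H](C)O[Si](C)(C)C(C)(C)C
F6 | step 13 | 3α-(2R)-2-methylbutanoate of F5 | CC[Si](CC)(CC)O[C@H]1[C@@H](OC(=O)[C@H](C)CC)[C@H]2C(C)=CC[C@@H](C(C)C)[C@@H]2[C@H]1[C@@H](C)O[Si](C)(C)C(C)(C)C
F7 | step 13 | 2α-alcohol from F6 (3α-(2R)-2-methylbutanoyloxy, H-3a β, H-7a α) | O[C@H]1[C@@H](OC(=O)[C@H](C)CC)[C@H]2C(C)=CC[C@@H](C(C)C)[C@@H]2[C@H]1[C@@H](C)O[Si](C)(C)C(C)(C)C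
F8 | step 15 | 4α,5α-epoxide of 21 (C4/C5 epimer of 22) | O=C1[C@@H](OC(=O)[C@H](C)CC)[C@H]2[C@@]3(C)O[C@H]3C[C@@H](C(C)C)[C@@H]2[C@H]1[C@@H](C)O[Si](C)(C)C(C)(C)C
F9 | step 15 | 5α-hydroxy epimer of 23 | C=C1[C@H]2[C@@H]([C@@H]([C@@H](C)O[Si](C)(C)C(C)(C)C)C(=O)[C@H]2OC(=O)[C@H](C)CC)[C@H](C(C)C)C[C@@H]1O
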